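**Plan**
- Retrosynthesis: cut the depside ester bond between the ring A C4 oxygen and the ring B C1' carbonyl, then cut ring A at C3–C4 and C5–C6.
- Enabling feature: ring A has its ester on C1 para to the C4 oxygen and a separate methyl ether on C2. C3–C2–C1–C6 is therefore the diene C3–C4–C5–C6 of a 4-methoxy-2-pyrone-5-carboxylate, and C4–C5 is an O-silyl ynol ether.
- Forward: the pyrone ring is built first from methyl acetoacetate and methylmalonyl dichloride. Ring A arises from it by [4+2] cycloaddition with 1-(triisopropylsilyloxy)propyne and loss of CO2, so its two oxygens emerge already differentiated as OCH3 and OSi.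
- Ring B is bought as methyl atrarate, formylated at its only free carbon C5', benzylated and saponified.
- Desilylation, trifluoroacetic anhydride esterification of the two hindered halves and hydrogenolysis finish the route.
- Stereochemistry: the target has no stereocentre. The few centres formed on the way are transient, racemic and erased.

Key step: step 5

Remark on numbering: ring A is numbered from the ester-bearing carbon C1 (OCH3 on C2, depside oxygen on C4). Ring B is primed and numbered from the carbon bearing the depside carbonyl, C1' (OH on C2' and C4', CHO on C5'). The pyrone is numbered O1, C2 (C=O) to C6.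

**Step 1**
Reactants: 1 methylmalonic acid
Product: 2 methylmalonyl dichloride
Conditions: SOCl2, 50 → 75 °C; distillation under reduced pressure
Reagents that add atoms: thionyl chloride, O=S(Cl)Cl
Why: This is the standard conversion of a malonic acid into its bis(acid chloride) with thionyl chloride, in which the gaseous by-products leave and the product is purified by distillation.

**Step 2**
Reactants: 2 methylmalonyl dichloride; 3 methyl acetoacetate
Product: 4 methyl 4-hydroxy-3,6-dimethyl-2-oxo-2H-pyran-5-carboxylate
Conditions: PhMe, 80 °C, N2 sweep
Reagents that add atoms: none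
Why: Double acylation of a β-keto ester by a malonyl dichloride (C-acylation of the active methylene, O-acylation of the ketone enol) is the established annulation to 4-hydroxy-2-pyrone-5-carboxylates, and because the bis-electrophile is symmetric and C3 ends up blocked by methyl, neither a regioisomer nor a second annulation can arise.

**Step 3**
Reactants: 4 methyl 4-hydroxy-3,6-dimethyl-2-oxo-2H-pyran-5-carboxylate
Product: 5 methyl 4-methoxy-3,6-dimethyl-2-oxo-2H-pyran-5-carboxylate
Conditions: Me2SO4, K2CO3, acetone, reflux
Reagents that add atoms: dimethyl sulfate, COS(=O)(=O)OC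
Why: Williamson-type O-alkylation of the vinylogous acid with a hard methylating agent and carbonate in acetone is the usual entry to 4-methoxy-2-pyrones and favours the C4 oxygen over the lactone carbonyl oxygen.

**Step 4**
Reactants: 6 propyne
Product: 9 1-(triisopropylsilyloxy)prop-1-yne, via 1-propynyllithium 7 (not isolated), via lithium ynolate 8 (not isolated)
Conditions: n-BuLi, THF, −78 °C; t-BuOOLi (from t-BuOOH, LiN(SiMe3)2), −78 → 0 °C; i-Pr3SiOTf, −78 → 0 °C
Reagents that add atoms: tert-butyl hydroperoxide, CC(C)(C)OO; triisopropylsilyl trifluoromethanesulfonate, CC(C)[Si](OS(=O)(=O)C(F)(F)F)(C(C)C)C(C)C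
Why: Oxygen transfer from lithium tert-butyl peroxide to a lithium acetylide is a known route to lithium ynolates, and a bulky triisopropylsilyl electrophile traps them on oxygen to give the distillable siloxyalkyne rather than the silylketene.

**Step 5**
Reactants: 5 methyl 4-methoxy-3,6-dimethyl-2-oxo-2H-pyran-5-carboxylate; 9 1-(triisopropylsilyloxy)prop-1-yne
Product: 11 methyl 2-methoxy-3,5,6-trimethyl-4-(triisopropylsilyloxy)benzoate, via bridged bicyclic lactone 10 (not isolated)
Conditions: AgNTf2 (10 mol %), 4 Å MS, ClCH2CH2Cl, 70 °C, 9 (3 equiv) added by syringe pump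
Reagents that add atoms: none
Why: The alkyne adds across pyrone C3 and C6 in a strongly asynchronous inverse-demand [4+2] cycloaddition: its methyl-bearing carbon, made nucleophilic by the silyloxy group, attacks C6 (the β-carbon of the C5 acrylate unit), the oxygen-bearing, ketenium-like carbon is then taken up by C3, and lactone 10 expels CO2 in a retro-[4+2] step that makes the benzene irreversibly. The closest known reaction type is the Diels–Alder/decarboxylation benzannulation of 2-pyrone-5-carboxylates with ynamines, ynol ethers, siloxyalkynes and ketene acetals, together with the AgNTf2-catalysed formal cycloadditions of siloxyalkynes with enones and 1,2-diazines. Ring A closes in an intermolecular 4+2 mode, four carbons coming from pyrone C3–C6 and two from the alkyne, the new bonds being ring A C3–C4 and C5–C6. The two bridgehead stereocentres of 10 form as a racemate, are fixed relative to each other by the bicycle and vanish on aromatisation, so nothing needs to be controlled. The selectivity needed is regiochemical (silyloxy carbon to C3, hence oxygen para to the ester), and matched polarisation secures it, since attack of the alkyne on C6 first and attack of the methoxy-activated C3 on the silver-bound alkyne first both lead to the same isomer. The silver salt and the slow feed of excess 9 are chosen because the pyrone is tetrasubstituted and its methoxy group lowers its electrophilicity, a handicap for a concerted process that becomes a help for the second bond of a stepwise one.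

**Step 6**
Reactants: 11 methyl 2-methoxy-3,5,6-trimethyl-4-(triisopropylsilyloxy)benzoate
Product: 12 methyl 4-hydroxy-2-methoxy-3,5,6-trimethylbenzoate
Conditions: Bu4NF, AcOH, THF, 0 °C → rt
Reagents that add atoms: none
Why: Fluoride-induced cleavage of an aryl silyl ether is driven by the Si–F bond and the good phenoxide leaving group, and the acetic acid buffer keeps the methyl ester untouched.

**Step 7**
Reactants: 13 methyl 2,4-dihydroxy-3,6-dimethylbenzoate (methyl atrarate)
Product: 15 methyl 5-formyl-2,4-dihydroxy-3,6-dimethylbenzoate, via α-chloro ether 14 (not isolated)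
Conditions: Cl2CHOMe, TiCl4, CH2Cl2, 0 °C → rt; then aq. HCl
Reagents that add atoms: dichloromethyl methyl ether, COC(Cl)Cl; water, O
Why: In this Rieche formylation the titanium-bound phenol directs Friedel–Crafts attack of the chloro(methoxy)carbenium ion to C5', the only unsubstituted ring carbon (ortho to the 4'-OH, para to the 2'-OH), and the α-chloro ether is hydrolysed to the aldehyde on work-up.

**Step 8**
Reactants: 15 methyl 5-formyl-2,4-dihydroxy-3,6-dimethylbenzoate
Product: 16 methyl 2,4-bis(benzyloxy)-5-formyl-3,6-dimethylbenzoate
Conditions: BnBr, K2CO3, DMF, 60 °C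
Reagents that add atoms: benzyl bromide, BrCc1ccccc1
Why: Williamson etherification in warm DMF overcomes the hydrogen bonds of the 2'-OH to the ester and of the 4'-OH to the aldehyde, so both phenols are masked without touching the aldehyde.

**Step 9**
Reactants: 16 methyl 2,4-bis(benzyloxy)-5-formyl-3,6-dimethylbenzoate
Product: 18 2,4-bis(benzyloxy)-5-formyl-3,6-dimethylbenzoic acid, via potassium carboxylate 17 (not isolated)
Conditions: KOH, DMSO–H2O, 80 °C; then aq. HCl
Reagents that add atoms: potassium hydroxide, [K+].[OH-]
Why: Saponification of a di-ortho-substituted benzoate calls for poorly solvated hydroxide in aqueous DMSO, conditions that benzyl ethers tolerate and under which the non-enolisable, electron-rich and flanked aldehyde should resist Cannizzaro disproportionation.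

**Step 10**
Reactants: 12 methyl 4-hydroxy-2-methoxy-3,5,6-trimethylbenzoate; 18 2,4-bis(benzyloxy)-5-formyl-3,6-dimethylbenzoic acid
Product: 20 methyl 4-{[2,4-bis(benzyloxy)-5-formyl-3,6-dimethylbenzoyl]oxy}-2-methoxy-3,5,6-trimethylbenzoate, via mixed trifluoroacetic anhydride 19 (not isolated)
Conditions: (CF3CO)2O, PhMe, 0 °C → rt
Reagents that add atoms: none
Why: In the trifluoroacetic anhydride esterification the mixed anhydride of an electron-rich 2,6-disubstituted benzoic acid ionises towards a slim, linear acylium ion, which is the standard way to join di-ortho-substituted acids to di-ortho-substituted phenols in depside synthesis.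

**Step 11**
Reactants: 20 methyl 4-{[2,4-bis(benzyloxy)-5-formyl-3,6-dimethylbenzoyl]oxy}-2-methoxy-3,5,6-trimethylbenzoate
Product: 21 methyl 4-[(5-formyl-2,4-dihydroxy-3,6-dimethylbenzoyl)oxy]-2-methoxy-3,5,6-trimethylbenzoate (CNP0316552.0)
Conditions: H2 (1 atm), Pd/C, EtOAc, rt, stopped after uptake of two equivalents
Reagents that add atoms: none
Why: Catalytic hydrogenolysis of aryl benzyl ethers in a neutral solvent is faster than reduction of the aryl aldehyde, which is further deactivated by its hydrogen bond to the freed 4'-OH, while the hindered depside ester, the methyl ester and the methyl ether are inert.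

**Compound list**
1 | methylmalonic acid | CC(C(O)=O)C(O)=O | starting material
2 | methylmalonyl dichloride | CC(C(Cl)=O)C(Cl)=O | intermediate
3 | methyl acetoacetate | COC(=O)CC(C)=O | starting material
4 | methyl 4-hydroxy-3,6-dimethyl-2-oxo-2H-pyran-5-carboxylate | COC(=O)C1=C(C)OC(=O)C(C)=C1O | intermediate
5 | methyl 4-methoxy-3,6-dimethyl-2-oxo-2H-pyran-5-carboxylate | COC(=O)C1=C(C)OC(=O)C(C)=C1OC | intermediate
6 | propyne | CC#C | starting material
7 | 1-propynyllithium (not isolated) | [Li]C#CC | intermediate
8 | lithium prop-1-yn-1-olate (not isolated) | CC#C[O-].[Li+] | intermediate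
9 | 1-(triisopropylsilyloxy)prop-1-yne | CC#CO[Si](C(C)C)(C(C)C)C(C)C | intermediate
10 | methyl 5-methoxy-1,4,7-trimethyl-3-oxo-8-(triisopropylsilyloxy)-2-oxabicyclo[2.2.2]octa-5,7-diene-6-carboxylate (racemic, one enantiomer drawn, not isolated) | C[C@@]12OC(=O)[C@@](C)(C(OC)=C1C(=O)OC)C(O[Si](C(C)C)(C(C)C)C(C)C)=C2C | intermediate
11 | methyl 2-methoxy-3,5,6-trimethyl-4-(triisopropylsilyloxy)benzoate | COC(=O)c1c(C)c(C)c(O[Si](C(C)C)(C(C)C)C(C)C)c(C)c1OC | intermediate
12 | methyl 4-hydroxy-2-methoxy-3,5,6-trimethylbenzoate | COC(=O)c1c(C)c(C)c(O)c(C)c1OC | intermediate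
13 | methyl 2,4-dihydroxy-3,6-dimethylbenzoate (methyl atrarate) | COC(=O)c1c(C)cc(O)c(C)c1O | starting material
14 | methyl 5-[chloro(methoxy)methyl]-2,4-dihydroxy-3,6-dimethylbenzoate (racemic at the chloro ether carbon, not isolated) | COC(=O)c1c(C)c(C(Cl)OC)c(O)c(C)c1O | intermediate
15 | methyl 5-formyl-2,4-dihydroxy-3,6-dimethylbenzoate | COC(=O)c1c(C)c(C=O)c(O)c(C)c1O | intermediate
16 | methyl 2,4-bis(benzyloxy)-5-formyl-3,6-dimethylbenzoate | COC(=O)c1c(C)c(C=O)c(OCc2ccccc2)c(C)c1OCc1ccccc1 | intermediate
17 | potassium 2,4-bis(benzyloxy)-5-formyl-3,6-dimethylbenzoate (not isolated) | [K+].[O-]C(=O)c1c(C)c(C=O)c(OCc2ccccc2)c(C)c1OCc1ccccc1 | intermediate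
18 | 2,4-bis(benzyloxy)-5-formyl-3,6-dimethylbenzoic acid | OC(=O)c1c(C)c(C=O)c(OCc2ccccc2)c(C)c1OCc1ccccc1 | intermediate
19 | 2,4-bis(benzyloxy)-5-formyl-3,6-dimethylbenzoic trifluoroacetic anhydride (not isolated) | O=C(OC(=O)C(F)(F)F)c1c(C)c(C=O)c(OCc2ccccc2)c(C)c1OCc1ccccc1 | intermediate
20 | methyl 4-{[2,4-bis(benzyloxy)-5-formyl-3,6-dimethylbenzoyl]oxy}-2-methoxy-3,5,6-trimethylbenzoate | COC(=O)c1c(C)c(C)c(OC(=O)c2c(C)c(C=O)c(OCc3ccccc3)c(C)c2OCc2ccccc2)c(C)c1OC | intermediate
21 | methyl 4-[(5-formyl-2,4-dihydroxy-3,6-dimethylbenzoyl)oxy]-2-methoxy-3,5,6-trimethylbenzoate (CNP0316552.0) | COC(=O)c1c(C)c(C)c(OC(=O)c2c(C)c(C=O)c(O)c(C)c2O)c(C)c1OC | target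

**Step count**
Total step count: 11.
Longest linear sequence: 7 (steps 1, 2, 3, 5, 6, 10, 11, from methylmalonic acid).

**Steps most likely to fail**

Step 5 (cycloaddition).
- Risk: the tetrasubstituted, methoxy-donated pyrone may react so slowly that the siloxyalkyne is consumed first. The competing processes are silver-induced oligomerisation, hydration, and silyl migration to the silylketene.
- Fallback: ring A is made by substitution of an existing arene instead of by annulation. It sets out from 15 and comes back at 12.
- Ionic hydrogenation of the aldehyde of 15 (Et3SiH, CF3CO2H) should give methyl 2,4-dihydroxy-3,5,6-trimethylbenzoate F1.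
- One equivalent of BnBr with K2CO3 in acetone alkylates the non-chelated 4-OH to give methyl 4-(benzyloxy)-2-hydroxy-3,5,6-trimethylbenzoate F2.
- MeI and K2CO3 in DMF then methylate the chelated 2-OH to give methyl 4-(benzyloxy)-2-methoxy-3,5,6-trimethylbenzoate F3, and hydrogenolysis (H2, Pd/C, EtOAc) delivers 12.

Step 9 (saponification).
- Risk: the flanked ester may resist hydroxide for so long that the aldehyde is lost. The likely processes are Cannizzaro disproportionation and base-induced condensation through the acidified C6' methyl group.
- Fallback: acid-mediated ester cleavage and no protecting groups. It sets out from 15 and comes back at 21, bypassing 16 to 20.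
- Cold concentrated H2SO4 cleaves the ester of 15 through the acylium ion, the pathway typical of 2,6-disubstituted benzoates. Pouring onto ice gives 5-formyl-2,4-dihydroxy-3,6-dimethylbenzoic acid F4.
- Both hydroxyls of this acid are tied up in hydrogen bonds (2'-OH to the acid, 4'-OH to the aldehyde) and flanked by the C3' methyl group. It can therefore be condensed directly with 12 using dicyclohexylcarbodiimide in toluene to give 21. This is a known protecting-group-free depside condensation of formyl-bearing phenolic acids.

Step 10 (esterification).
- Risk: with two di-ortho-substituted partners, acylation may be slower than trifluoroacetylation of phenol 12. It may also be slower than acid-induced loss of the 2'-benzyl group from the acylium ion.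
- Fallback: fluoride-mediated silicon-to-acyl exchange instead of acidic acylium chemistry, which also makes step 6 unnecessary. It sets out from 18 and 11 and comes back at 20.
- Cyanuric fluoride and pyridine in CH2Cl2 convert 18 into 2,4-bis(benzyloxy)-5-formyl-3,6-dimethylbenzoyl fluoride F5, a small and stable acyl donor.
- Catalytic Bu4NF in THF then unmasks the phenoxide of 11 in the presence of this fluoride. Each acylation releases fluoride again, and the product is 20.

**Further compounds**
F1 | step 5 | methyl 2,4-dihydroxy-3,5,6-trimethylbenzoate | COC(=O)c1c(C)c(C)c(O)c(C)c1O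
F2 | step 5 | methyl 4-(benzyloxy)-2-hydroxy-3,5,6-trimethylbenzoate | COC(=O)c1c(C)c(C)c(OCc2ccccc2)c(C)c1O
F3 | step 5 | methyl 4-(benzyloxy)-2-methoxy-3,5,6-trimethylbenzoate | COC(=O)c1c(C)c(C)c(OCc2ccccc2)c(C)c1OC
F4 | step 9 | 5-formyl-2,4-dihydroxy-3,6-dimethylbenzoic acid | OC(=O)c1c(C)c(C=O)c(O)c(C)c1O
F5 | step 10 | 2,4-bis(benzyloxy)-5-formyl-3,6-dimethylbenzoyl fluoride | O=C(F)c1c(C)c(C=O)c(OCc2ccccc2)c(C)c1OCc1ccccc1
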